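The substrate left over in the east flask, a quarter of the charge at the last reading, was what you asked about. Your hunch was that the enzyme had died on it and that a fresh dose would finish the job.

common to all: free enzyme 10 µM

| flask | substrate | temperature | remark | time |
|---|---|---|---|---|
| east | 0.10 M | 40 °C | the very flask that is asked about, followed so far |  |
| south-west | 0.15 M | 46 °C | run made earlier |  |
| flask | 0.10 M | 40 °C |  | 12 h |

| run | time / min | product / % |
|---|---|---|
| east | 30.0 | 58.9 |
| east | 80.0 | 67.5 |
| east | 150 | 70.1 |
| east | 240 | 71.8 |
| east | 360 | 72.6 |
| east | 480 | 72.3 |
| east | 600 | 73.9 |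
| south-west | 1.50 | 24.4 |
| south-west | 5.00 | 43.0 |
| south-west | 10.0 | 51.5 |
| south-west | 15.0 | 57.5 |
| south-west | 20.0 | 60.0 |
| south-west | 25.0 | 61.4 |
| south-west | 30.0 | 62.5 |

(standard deviation of a reading: 0.5 percentage points)

- violet: change nothing and wait 25 h more
- green: at 12 h raise the temperature by 10 K, then wait 25 h
- grey: at 12 h take out 90% of the product then present, then wait 25 h
- amber: at 12 h add free enzyme, 50.0% of the amount charged, then wait 25 h

- what is taken out of product is counted as made
- candidate steps: free enzyme -> unfolded enzyme; substrate + free enzyme <-> complex; complex <-> free enzyme + product; free enzyme <-> dormant form; 2 free enzyme -> spent catalyst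
- additions bring no volume worth counting

- product, in percent of the substrate first charged, at 12 h
- the option that brings most further product ("none" if no option brings more than 2 percentage points) (violet / green / grey / amber / none)
- product present, with what was taken out counted in, in percent of the substrate first charged, after violet
- product present, with what was taken out counted in, in percent of the substrate first charged, after amber

I counted turnovers. At its last reading the east flask had made 7390 product molecules per enzyme charged; I call this the turnover bill, product made divided by free enzyme charged. The warmer south-west run, with the same enzyme charge, had paid 9380 by its last reading, more than the east bill, and in 30.0 min. The temperatures and the substrate charges differ, so this was a reading and no proof that the enzyme in the east flask could still work. I took its flattening for a ceiling on product, an equilibrium limit. From its last three readings I said about 72.9% at 12 h. I expected waiting and a fresh dose each to land near 73.9%, and I chose grey, which moves the mixture off that ceiling.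

The forecast said 73.3%, with grey best, 73.8% after violet and 74% after amber, and held that the enzyme “fades slowly but is not gone”.

The flask gave 73.1%, a bill of 7310, with grey best at 9.3 percentage points gained, 73.9% after violet and 74.6% after amber.

    free enzyme → unfolded enzyme (k = 2.20 × 10⁻⁴ min⁻¹, Ea = 227 kJ mol⁻¹)
    substrate + free enzyme ⇌ complex (K = 14.0 L mol⁻¹, k = 2.70 × 10⁵ L mol⁻¹ min⁻¹, Ea = 34.0 kJ mol⁻¹, ΔH = −18.0 kJ mol⁻¹)
    complex ⇌ free enzyme + product (K = 0.210 M, k = 4900 min⁻¹, Ea = 57.0 kJ mol⁻¹, ΔH = 14.0 kJ mol⁻¹)
    free enzyme ⇌ dormant form (K = 1.10, k = 0.140 min⁻¹, Ea = 92.0 kJ mol⁻¹, ΔH = −14.0 kJ mol⁻¹)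
    2 free enzyme → spent catalyst (k = 1.40 × 10⁵ L mol⁻¹ min⁻¹, Ea = 42.0 kJ mol⁻¹)
    (constants at 40 °C)

At 720 min spent catalyst was 99.6% of the enzyme charged and free enzyme 0.125%, yet the half-life of substrate by its forward binding alone was 3.4 h, shorter than the 25 h of further waiting. In that waiting the flask gained 0.76 points. The neighbour flask charged with 2.5 × 10⁻⁵ M of free enzyme stood at 73.8% at 720 min, a bill of 2950 per enzyme charged.

(The earlier runs and the new flask come from a simulation with constants of no real substance, noise included.)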